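**Retrosynthetic overview**
- Kurarinone ⇒ C2–C1′ bond: rhodium-catalysed enantioselective conjugate addition of a MOM-protected 2,4-dihydroxyphenylboronic acid (ring B, from resorcinol) to an 8-lavandulyl-7-hydroxy-5-methoxychromone; this sets 2S.
- Chromone ⇒ ring C closed by the enaminone method from a ring A methyl ketone, itself made by ortho-lithiation and acetylation.
- Key disconnection: the aryl C8–CH2 bond, formed in a one-pot ortho-lithiation / iron-catalysed radical cross-coupling of a di-ortho-alkoxy aryl Grignard reagent with (S)-lavandulyl bromide.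
- (S)-Lavandulyl bromide ⇒ (S)-lavandulic acid ⇒ enantioselective α-prenylation of 3-methylbut-2-enoic acid; this sets the side-chain centre.
- Ring order: rings A and B are bought as resorcinol (ring A is brought to the 1,3,5-trioxygenated pattern by C–H borylation/oxidation); ring C is the only ring formed (step 9) and reaches the flavanone level in step 12.

Assumption: the target is the (2S, side-chain 2R) isomer exactly as drawn in the SMILES, and the chiral tetramine and the bisphosphine ligand are available in both antipodes so that the sense of induction can be matched.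

**Route**

Step 1
Reactants: 1 3-methylbut-2-enoic acid; 2 1-bromo-3-methylbut-2-ene (prenyl bromide)
Product: 4 (2S)-5-methyl-2-(prop-1-en-2-yl)hex-4-enoic acid [(S)-lavandulic acid], via dilithium dienediolate 3 (not isolated)
Conditions: (R,R)-tetramine N1,N3-bis[(1R)-1-phenyl-2-(piperidin-1-yl)ethyl]propane-1,3-diamine (1.05 equiv), n-BuLi (4.0 equiv), THF, 0 °C; 1, 0 °C, 1 h; 2, −78 °C; 1 M HCl work-up (tetramine recovered)
Reagents that add atoms: none
Why: Direct enantioselective alkylation of a carboxylic acid dienediolate held in a mixed aggregate with a chiral dilithium amide (Zakarian-type traceless auxiliary): the dienediolate reacts at its α-carbon with the allylic bromide by SN2, the amide shields one face and sets the S centre (by analogy with its arylacetic acid alkylations; the (S,S)-tetramine is used if the sense proves opposite), and the double bond ends up deconjugated as the isopropenyl group.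

Step 2
Reactants: 4 (S)-lavandulic acid
Product: 5 (2S)-5-methyl-2-(prop-1-en-2-yl)hex-4-en-1-ol [(S)-lavandulol]
Conditions: LiAlH4, Et2O, 0 °C → rt; aqueous NaOH work-up
Reagents that add atoms: none
Why: Lithium aluminium hydride reduction of the carboxylate to the primary alcohol; the isolated alkenes are inert and the lithium carboxylate is not enolised, so the α-centre is kept.

Step 3
Reactants: 5 (S)-lavandulol
Product: 6 (5S)-6-bromo-2-methyl-5-(prop-1-en-2-yl)hex-2-ene [(S)-lavandulyl bromide]
Conditions: CBr4, PPh3, CH2Cl2, 0 °C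
Reagents that add atoms: carbon tetrabromide BrC(Br)(Br)Br
Why: Appel reaction, in which the alkoxyphosphonium salt is displaced by bromide at the primary carbon, so the adjacent stereocentre is untouched.

Step 4
Reactants: 7 resorcinol
Product: 8 1,3-bis(methoxymethoxy)benzene
Conditions: NaH, DMF, 0 °C; MOMCl, 0 °C → rt
Reagents that add atoms: chloromethyl methyl ether COCCl
Why: Williamson-type O-alkylation of the bis-phenoxide; MOM is chosen because it directs ortho-lithiation later and is removed by mild acid.

Step 5
Reactants: 8 1,3-bis(methoxymethoxy)benzene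
Product: 10 3,5-bis(methoxymethoxy)phenol, via pinacol arylboronate 9 (not isolated)
Conditions: [Ir(OMe)(cod)]2 (1 mol%), 4,4'-di-tert-butyl-2,2'-bipyridine (2 mol%), B2pin2 (0.55 equiv), THF, 80 °C; then NaOH, 30% H2O2, 0 °C → rt
Reagents that add atoms: hydrogen peroxide OO; bis(pinacolato)diboron CC1(C)OB(OC1(C)C)B1OC(C)(C)C(C)(C)O1 (its atoms are carried only in 9)
Why: Sterically controlled iridium-catalysed aromatic C–H borylation (Hartwig–Miyaura type) takes place only at C5, the one C–H with no ortho substituent, and basic peroxide oxidation with aryl migration from boron to oxygen gives the 1,3,5-trioxygenated ring.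

Step 6
Reactants: 10 3,5-bis(methoxymethoxy)phenol
Product: 11 1-methoxy-3,5-bis(methoxymethoxy)benzene
Conditions: MeI, K2CO3, acetone, 50 °C
Reagents that add atoms: iodomethane CI
Why: Williamson ether synthesis on the only free phenol installs the methyl ether that becomes the 5-OMe group.

Step 7 (key step)
Reactants: 11 1-methoxy-3,5-bis(methoxymethoxy)benzene; 6 (S)-lavandulyl bromide
Product: 14 5-methoxy-1,3-bis(methoxymethoxy)-2-[(2R)-5-methyl-2-(prop-1-en-2-yl)hex-4-en-1-yl]benzene, via aryllithium 12 (not isolated), via arylmagnesium bromide 13 (not isolated)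
Conditions: 11 (1.5 equiv), n-BuLi, THF, 0 °C, 1 h; MgBr2·OEt2, 0 °C → rt; TMEDA (1.2 equiv); this solution added over 1 h to 6 (1.0 equiv) and FeCl3 (5 mol%) in THF, 0 °C → rt
Reagents that add atoms: none
Why: Directed ortho-metalation between the two MOM ethers, transmetalation to magnesium and a Nakamura-type iron-catalysed Kumada cross-coupling, in which a low-valent aryl iron species abstracts bromine from 6 to give the primary lavandulyl radical that recombines at iron and is reductively eliminated to form the aryl–CH2 bond; di-ortho-substituted aryl Grignard reagents such as mesityl are competent partners, 3-exo closure of the homoallyl radical onto the isopropenyl group (about 10^4 s−1) is too slow to compete with capture, and the β-stereocentre never becomes a radical centre, so it is carried through unchanged (the descriptor reads R only because CH2Ar ranks below isopropenyl whereas CH2Br ranked above it).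

Step 8
Reactants: 14 the lavandulyl arene from step 7
Product: 16 1-{6-methoxy-2,4-bis(methoxymethoxy)-3-[(2R)-5-methyl-2-(prop-1-en-2-yl)hex-4-en-1-yl]phenyl}ethan-1-one, via aryllithium 15 (not isolated)
Conditions: n-BuLi, THF, 0 °C, 1 h; N-methoxy-N-methylacetamide, −78 → 0 °C; H2O
Reagents that add atoms: N-methoxy-N-methylacetamide CC(=O)N(C)OC
Why: A second directed ortho-metalation at one of the two equivalent ring positions flanked by OMOM and OMe, then Weinreb amide acylation, whose chelated tetrahedral intermediate prevents over-addition and gives the methyl ketone.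

Step 9
Reactants: 16 the methyl ketone from step 8
Product: 18 7-hydroxy-5-methoxy-8-[(2R)-5-methyl-2-(prop-1-en-2-yl)hex-4-en-1-yl]-4H-chromen-4-one, via enaminone 17 (not isolated)
Conditions: Me2NCH(OMe)2 (neat), 100 °C; evaporate; then 2 M HCl in MeOH, 40 °C
Reagents that add atoms: N,N-dimethylformamide dimethyl acetal COC(OC)N(C)C
Why: Enaminone chromone synthesis: condensation of the methyl ketone with the amide acetal, then acid-mediated MOM cleavage and intramolecular oxa-Michael addition with loss of dimethylamine; only the hydroxyl ortho to the carbonyl can close ring C, which fixes 5-OMe, 7-OH and 8-lavandulyl.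

Step 10
Reactants: 8 1,3-bis(methoxymethoxy)benzene
Product: 19 1-bromo-2,4-bis(methoxymethoxy)benzene
Conditions: NBS, MeCN, 0 °C → rt
Reagents that add atoms: N-bromosuccinimide O=C1CCC(=O)N1Br
Why: Electrophilic aromatic bromination goes para to one MOM ether and ortho to the other, the position between the two ethers being more hindered.

Step 11
Reactants: 19 1-bromo-2,4-bis(methoxymethoxy)benzene
Product: 21 [2,4-bis(methoxymethoxy)phenyl]boronic acid, via aryllithium 20 (not isolated)
Conditions: n-BuLi, THF, −78 °C; B(Oi-Pr)3, −78 °C → rt; cold 1 M HCl to pH 5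
Reagents that add atoms: triisopropyl borate CC(C)OB(OC(C)C)OC(C)C; water O
Why: Bromine–lithium exchange, trapping of the chelation-stabilised aryllithium with a trialkyl borate and hydrolysis give the arylboronic acid.

Step 12
Reactants: 18 the chromone from step 9; 21 [2,4-bis(methoxymethoxy)phenyl]boronic acid
Product: 22 (2S)-2-[2,4-bis(methoxymethoxy)phenyl]-7-hydroxy-5-methoxy-8-[(2R)-5-methyl-2-(prop-1-en-2-yl)hex-4-en-1-yl]-2,3-dihydro-4H-chromen-4-one
Conditions: [Rh(OH)(cod)]2 (3 mol%), (S)-MeO-F12-BIPHEP = (S)-(6,6'-dimethoxybiphenyl-2,2'-diyl)bis[bis(3,4,5-trifluorophenyl)phosphane] (6.5 mol%), 21 (3 equiv), toluene/H2O 10:1, 35 °C, no added base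
Reagents that add atoms: none
Why: Rhodium-catalysed enantioselective 1,4-addition of an arylboronic acid to a chromone (Hayashi–Miyaura reaction) with an electron-poor atropisomeric bisphosphine, in which the aryl–rhodium species adds to one face of C2=C3 under catalyst control and sets C2 as S (the same facial sense by which (S)-BINAP-type ligands give (S)-3-arylcyclohexanones; the (R)-ligand is used if the sense proves opposite), the remote side-chain centre has no influence, and base-free conditions avoid retro-oxa-Michael opening of the flavanone.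

Step 13
Reactants: 22 the bis-MOM flavanone from step 12
Product: 23 kurarinone
Conditions: 2 M HCl in MeOH/THF, rt
Reagents that add atoms: none
Why: Acid-catalysed MOM acetal cleavage by transacetalisation to methanol; dilute acid at room temperature leaves the prenyl and isopropenyl alkenes alone and does not open the flavanone ring, so both stereocentres are preserved.

**Compound list**
1 | 3-methylbut-2-enoic acid | CC(C)=CC(=O)O | starting material
2 | 1-bromo-3-methylbut-2-ene (prenyl bromide) | CC(C)=CCBr | starting material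
3 | dilithium dienediolate of 3-methylbut-2-enoic acid | [Li+].[Li+].[O-]C([O-])=CC(C)=C | intermediate
4 | (2S)-5-methyl-2-(prop-1-en-2-yl)hex-4-enoic acid | C=C(C)[C@H](CC=C(C)C)C(=O)O | intermediate
5 | (2S)-5-methyl-2-(prop-1-en-2-yl)hex-4-en-1-ol | C=C(C)[C@H](CC=C(C)C)CO | intermediate
6 | (5S)-6-bromo-2-methyl-5-(prop-1-en-2-yl)hex-2-ene | C=C(C)[C@H](CC=C(C)C)CBr | intermediate
7 | resorcinol | Oc1cccc(O)c1 | starting material
8 | 1,3-bis(methoxymethoxy)benzene | COCOc1cccc(OCOC)c1 | intermediate
9 | 2-[3,5-bis(methoxymethoxy)phenyl]-4,4,5,5-tetramethyl-1,3,2-dioxaborolane | COCOc1cc(OCOC)cc(c1)B1OC(C)(C)C(C)(C)O1 | intermediate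
10 | 3,5-bis(methoxymethoxy)phenol | COCOc1cc(O)cc(OCOC)c1 | intermediate
11 | 1-methoxy-3,5-bis(methoxymethoxy)benzene | COCOc1cc(OC)cc(OCOC)c1 | intermediate
12 | [4-methoxy-2,6-bis(methoxymethoxy)phenyl]lithium | [Li]c1c(OCOC)cc(OC)cc1OCOC | intermediate
13 | bromo[4-methoxy-2,6-bis(methoxymethoxy)phenyl]magnesium | Br[Mg]c1c(OCOC)cc(OC)cc1OCOC | intermediate
14 | 5-methoxy-1,3-bis(methoxymethoxy)-2-[(2R)-5-methyl-2-(prop-1-en-2-yl)hex-4-en-1-yl]benzene | C=C(C)[C@H](CC=C(C)C)Cc1c(OCOC)cc(OC)cc1OCOC | intermediate
15 | {6-methoxy-2,4-bis(methoxymethoxy)-3-[(2R)-5-methyl-2-(prop-1-en-2-yl)hex-4-en-1-yl]phenyl}lithium | C=C(C)[C@H](CC=C(C)C)Cc1c(OCOC)cc(OC)c([Li])c1OCOC | intermediate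
16 | 1-{6-methoxy-2,4-bis(methoxymethoxy)-3-[(2R)-5-methyl-2-(prop-1-en-2-yl)hex-4-en-1-yl]phenyl}ethan-1-one | C=C(C)[C@H](CC=C(C)C)Cc1c(OCOC)cc(OC)c(C(C)=O)c1OCOC | intermediate
17 | (2E)-3-(dimethylamino)-1-{6-methoxy-2,4-bis(methoxymethoxy)-3-[(2R)-5-methyl-2-(prop-1-en-2-yl)hex-4-en-1-yl]phenyl}prop-2-en-1-one | C=C(C)[C@H](CC=C(C)C)Cc1c(OCOC)cc(OC)c(C(=O)/C=C/N(C)C)c1OCOC | intermediate
18 | 7-hydroxy-5-methoxy-8-[(2R)-5-methyl-2-(prop-1-en-2-yl)hex-4-en-1-yl]-4H-chromen-4-one | C=C(C)[C@H](CC=C(C)C)Cc1c(O)cc(OC)c2c(=O)ccoc12 | intermediate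
19 | 1-bromo-2,4-bis(methoxymethoxy)benzene | COCOc1ccc(Br)c(OCOC)c1 | intermediate
20 | [2,4-bis(methoxymethoxy)phenyl]lithium | [Li]c1ccc(OCOC)cc1OCOC | intermediate
21 | [2,4-bis(methoxymethoxy)phenyl]boronic acid | COCOc1ccc(B(O)O)c(OCOC)c1 | intermediate
22 | (2S)-2-[2,4-bis(methoxymethoxy)phenyl]-7-hydroxy-5-methoxy-8-[(2R)-5-methyl-2-(prop-1-en-2-yl)hex-4-en-1-yl]-2,3-dihydro-4H-chromen-4-one | C=C(C)[C@H](CC=C(C)C)Cc1c(O)cc(OC)c2c1O[C@H](c1ccc(OCOC)cc1OCOC)CC2=O | intermediate
23 | kurarinone, (2S)-2-(2,4-dihydroxyphenyl)-7-hydroxy-5-methoxy-8-[(2R)-5-methyl-2-(prop-1-en-2-yl)hex-4-en-1-yl]-2,3-dihydro-4H-chromen-4-one | C=C(C)[C@H](CC=C(C)C)Cc1c(O)cc(OC)c2c1O[C@H](c1ccc(O)cc1O)CC2=O | target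

**Step count and risks**
Total step count: 13. Longest linear sequence: 8 steps (resorcinol: steps 4, 5, 6, 7, 8, 9, 12, 13; the side-chain branch 1, 2, 3, 7, 8, 9, 12, 13 is equally long).

The three steps most likely to fail:

Step 7 (iron-catalysed radical coupling). The aryl Grignard reagent is di-ortho-alkoxy-substituted and chelating, and the lavandulyl radical could lose its allylic β-hydrogen or rearrange. The fallback sets out from 11 and 6 and comes back at 14. Compound 11 is lithiated to 12 as before and quenched with I2 (THF, −78 °C) to give 2-iodo-5-methoxy-1,3-bis(methoxymethoxy)benzene F1. F1 and 6 are then joined by a nickel/photoredox cross-electrophile coupling (NiCl2·glyme, 4,4'-di-tert-butyl-2,2'-bipyridine, [Ir(dF(CF3)ppy)2(dtbbpy)]PF6, (Me3Si)3SiH, Na2CO3, DME, blue LEDs, rt). Here the arene enters as an electrophile by oxidative addition to zerovalent nickel and the lavandulyl radical is made by silyl-radical bromine abstraction, so neither a hindered aryl Grignard reagent nor low-valent iron is needed.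

Step 12 (enantioselective aryl addition). The boronic acid is ortho-substituted and prone to protodeboronation, the chromone is electron-rich and carries a free phenol, and the facial sense must be confirmed. The fallback sets out from 16 and 19 and comes back at 23. Compound 19 is lithiated to 20 as in step 11 and formylated with DMF to give 2,4-bis(methoxymethoxy)benzaldehyde F2. Claisen–Schmidt condensation of 16 with F2 (KOH, EtOH, rt) gives the protected chalcone (2E)-3-[2,4-bis(methoxymethoxy)phenyl]-1-{6-methoxy-2,4-bis(methoxymethoxy)-3-[(2R)-lavandulyl]phenyl}prop-2-en-1-one F3. Treatment with 3 M HCl in MeOH in the dark removes the four MOM groups to give kuraridin F4. NaOAc in EtOH at 60 °C closes ring C by reversible oxa-Michael addition to a roughly 1:1 mixture of 23 and its C2 epimer (2R)-2-epi-kurarinone F5. These are diastereomers because of the side-chain centre and are separated by preparative HPLC on a chiral stationary phase; F5 is re-equilibrated under the same conditions and recycled.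

Step 1 (enantioselective dienediolate alkylation). The α/γ ratio, the ee and the sense of induction are not established for this exact acid. The fallback sets out from 1 and 2 and comes back at 5. Acid 1 is converted with pivaloyl chloride/Et3N and then LiCl and (4S)-4-benzyloxazolidin-2-one into (4S)-4-benzyl-3-(3-methylbut-2-enoyl)oxazolidin-2-one F6. Deconjugative Evans alkylation (NaN(SiMe3)2, THF, −78 °C, then 2) takes place on the dienolate face opposite the benzyl group and gives (4S)-4-benzyl-3-[(2S)-5-methyl-2-(prop-1-en-2-yl)hex-4-enoyl]oxazolidin-2-one F7. LiBH4 (Et2O, H2O, 0 °C) cleaves F7 directly to 5 with recovery of the auxiliary.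

**Further compounds**
F1 | step 7 | 2-iodo-5-methoxy-1,3-bis(methoxymethoxy)benzene | COCOc1cc(OC)cc(OCOC)c1I
F2 | step 12 | 2,4-bis(methoxymethoxy)benzaldehyde | COCOc1ccc(C=O)c(OCOC)c1
F3 | step 12 | (2E)-3-[2,4-bis(methoxymethoxy)phenyl]-1-{6-methoxy-2,4-bis(methoxymethoxy)-3-[(2R)-5-methyl-2-(prop-1-en-2-yl)hex-4-en-1-yl]phenyl}prop-2-en-1-one | C=C(C)[C@H](CC=C(C)C)Cc1c(OCOC)cc(OC)c(C(=O)/C=C/c2ccc(OCOC)cc2OCOC)c1OCOC
F4 | step 12 | kuraridin, (2E)-1-{2,4-dihydroxy-6-methoxy-3-[(2R)-5-methyl-2-(prop-1-en-2-yl)hex-4-en-1-yl]phenyl}-3-(2,4-dihydroxyphenyl)prop-2-en-1-one | C=C(C)[C@H](CC=C(C)C)Cc1c(O)cc(OC)c(C(=O)/C=C/c2ccc(O)cc2O)c1O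
F5 | step 12 | (2R)-2-epi-kurarinone | C=C(C)[C@H](CC=C(C)C)Cc1c(O)cc(OC)c2c1O[C@@H](c1ccc(O)cc1O)CC2=O
F6 | step 1 | (4S)-4-benzyl-3-(3-methylbut-2-enoyl)oxazolidin-2-one | CC(C)=CC(=O)N1[C@@H](Cc2ccccc2)COC1=O
F7 | step 1 | (4S)-4-benzyl-3-[(2S)-5-methyl-2-(prop-1-en-2-yl)hex-4-enoyl]oxazolidin-2-one | C=C(C)[C@H](CC=C(C)C)C(=O)N1[C@@H](Cc2ccccc2)COC1=O
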